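I began from a one-step world, where a charge loses the same fraction of itself each minute and the fraction left after time t is exp(-kt). I wanted such a constant k for this scheme, and a way to apply it to each recipe.

    substrate + free catalyst ⇌ free catalyst + open intermediate (K1 = 0.29, k1 = 1000 /M/s)
    free catalyst + open intermediate ⇌ catalyst intermediate (K2 = 94 /M, k2 = 210 /M/s)
    coupling partner + catalyst intermediate → free catalyst + target (k3 = 580 /M/s)
    free catalyst ⇌ dormant form (K4 = 3.7, k4 = 0.086 /s)

in all of them: free catalyst 56 µM; time 40 min
- red: substrate 28 mM; coupling partner 84.0 mM (fed, over 30 min); all else is in the flask from the start; the feed brings no volume worth counting
- blue: substrate 28 mM (in portions, 3, over 30 min); coupling partner 84.0 mM; first portion at the start, last at 30 min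
- green: substrate 28 mM; coupling partner 84.0 mM; everything together at the start
- grey: substrate 28 mM (fed, over 30 min); coupling partner 84.0 mM; all else is in the flask from the start; the feed brings no volume worth counting

- the best flask by amount of target, in percent of the substrate charged; "all alike" if 1.5 percentage points covers them all (red / blue / green / grey / all alike)
- amount of target at the end, in percent of the substrate charged, red
- amount of target at the end, in percent of the substrate charged, blue
- amount of target at the end, in percent of the substrate charged, green
- amount of target at the end, in percent of the substrate charged, grey

The dormant balance leaves 21.3% of the catalyst free. At the balance of substrate and open intermediate, open intermediate makes up 22.5% of the pool, by which I mean the two together. At the charged coupling partner, 95.6% of the open intermediate that free catalyst captures goes on to target. Multiplying these shares by the capture constant and the catalyst charge gave 0.0323 /min, which I called the pool constant, the fraction of the pool that becomes target each minute, a pseudo-first-order constant. The substrate and open intermediate balance relaxes at 3.18 /min, far faster than the pool falls, so capture is the rate-limiting step. For green, this gave 72.5% target.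

Blue and grey look nearly the same: in both flasks the substrate arrives over 30 min, and its mean age at the end is 25.0 min, less than green's 40 min. I solved grey at both ends and joined them. The feed leaves a pool of 64.1% of the charge, and the tail then decays it, giving 53.6% target. Blue I summed portion by portion, which gave 51.8%, less than grey. Blue's portions sit further from the mean age than grey's even stream, and, measured against a portion of the mean age, blue's youngest portion keeps more pool than its oldest gives up.

Red starts without coupling partner, and catalyst intermediate splits evenly between going on to target and falling back when coupling partner stands at 4.59% of its charge, an amount the feed has delivered by 1.38 min. I put red below green, without a number of its own.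

The forecast put green first at 71%, with red 66%, grey 52% and blue 50.5%, and its ground for blue and grey was “Adding substrate late simply gives it less time”.

The simulation put green first at 71.1%, with red 67.4%, grey 51.7% and blue 50.2%. At 30.0 min, grey held 51.7% substrate and 14.1% open intermediate, a pool of 65.8% against my 64.1%. A neighbouring flask, like blue but with 0.034 mM of free catalyst, scales the pool constant to 0.0196 /min, and the same three portions then give 36.9% target. That flask ended with 35.4% target.

Its constants belong to no real substance; what happens was integrated by code.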